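**Assumption:** The target SMILES has no stereocentres (bulbocodin D is achiral), so "single enantiomer" does not apply and no stereocontrol is needed.

## Retrosynthetic overview

1. No rings are formed; all four benzene rings are purchased, and the route only makes C–C bonds between them.
2. The C4 benzyl CH2 comes from a diaryl ketone, which also directs BCl3 to cleave only the adjacent OMe (giving the C5-OH) and leaves the para OMe.
3. The ketone comes from Friedel–Crafts aroylation of a C2-symmetric 4-benzyl-3,5-dimethoxybibenzyl, where the two open ring-A positions are equivalent.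
4. The benzyl group between the two OMe groups comes from directed ortho-lithiation of the 3,5-dimethoxybibenzyl and benzylation.
5. The bibenzyl comes from a Horner–Wadsworth–Emmons (HWE) olefination followed by hydrogenation.

## Route

**Step 1**
Reactants: 1, diethyl (3,5-dimethoxybenzyl)phosphonate; 2, 3-isopropoxybenzaldehyde
Product: 3, (E)-1-[2-(3-isopropoxyphenyl)ethenyl]-3,5-dimethoxybenzene
Conditions: NaH, THF, 0 °C → rt
Reagents that add atoms: 2, 3-isopropoxybenzaldehyde, CC(C)Oc1cccc(C=O)c1
Why: HWE olefination of a benzylic phosphonate with an aryl aldehyde gives the stilbene; alkene geometry is irrelevant because it is reduced next.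

**Step 2**
Reactants: 3, the stilbene
Product: 4, 1-[2-(3-isopropoxyphenyl)ethyl]-3,5-dimethoxybenzene
Conditions: H2 (1 atm), 10% Pd/C, EtOAc, rt
Reagents that add atoms: none
Why: Catalytic hydrogenation of the stilbene C=C; methyl and isopropyl aryl ethers are inert, which is why ring B carries isopropyl and not benzyl.

**Step 3**
Reactants: 4, the bibenzyl; 5, 4-(benzyloxy)benzyl bromide
Product: 6, 2-[4-(benzyloxy)benzyl]-1,3-dimethoxy-5-[2-(3-isopropoxyphenyl)ethyl]benzene
Conditions: n-BuLi (1.1 equiv), THF, 0 °C → rt; CuI (1 equiv), −20 °C; then 5, −20 °C → rt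
Reagents that add atoms: 5, 4-(benzyloxy)benzyl bromide, BrCc1ccc(OCc2ccccc2)cc1
Why: Directed ortho-metalation occurs at the position flanked by both OMe groups, far faster than next to the single OiPr on ring B; the arylcopper is then alkylated by the benzylic bromide.

**Step 4**
Reactants: 6; 7, 4-(benzyloxy)benzoyl chloride
Product: 8, [4-(benzyloxy)phenyl]{3-[4-(benzyloxy)benzyl]-2,4-dimethoxy-6-[2-(3-isopropoxyphenyl)ethyl]phenyl}methanone
Conditions: 7 (1.1 equiv), SnCl4 (1.2 equiv), CH2Cl2, −20 → 0 °C
Reagents that add atoms: 7, 4-(benzyloxy)benzoyl chloride, O=C(Cl)c1ccc(OCc2ccccc2)cc1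
Why: Friedel–Crafts acylation goes to ring A because its open position is ortho and para to two OMe groups, while the other rings are only mono-alkoxy activated. The two open ring-A positions are symmetry-equivalent, and the ketone product is deactivated, so acylation stops at one.

**Step 5**
Reactants: 8
Product: 9, (4-hydroxyphenyl){2-hydroxy-3-(4-hydroxybenzyl)-6-[2-(3-hydroxyphenyl)ethyl]-4-methoxyphenyl}methanone
Conditions: BCl3 (about 8 equiv, 1 M in CH2Cl2), pentamethylbenzene (6 equiv), CH2Cl2, −78 → 0 °C; MeOH quench
Reagents that add atoms: none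
Why: BCl3 dealkylation cleaves the OMe ortho to the ketone through a six-membered boron chelate, and cleaves the two benzyl ethers and the isopropyl ether through stabilised cations trapped by pentamethylbenzene. The unchelated OMe para to the carbonyl is not cleaved by BCl3 at or below 0 °C.

**Step 6**
Reactants: 9
Product: 10, bulbocodin D
Conditions: Et3SiH (4 equiv), TFA/CH2Cl2 (1:2), 0 °C → rt
Reagents that add atoms: none
Why: Ionic hydrogenation; the protonated ketone and the derived benzhydryl cation are strongly stabilised by the ortho-OH/para-OMe ring and the para-hydroxyphenyl ring, so silane delivers hydride twice to give the diarylmethane without touching the phenols or the OMe.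

## Compound list

1 | diethyl (3,5-dimethoxybenzyl)phosphonate | COc1cc(CP(=O)(OCC)OCC)cc(OC)c1 | starting material
2 | 3-isopropoxybenzaldehyde | CC(C)Oc1cccc(C=O)c1 | starting material
3 | (E)-1-[2-(3-isopropoxyphenyl)ethenyl]-3,5-dimethoxybenzene | COc1cc(/C=C/c2cccc(OC(C)C)c2)cc(OC)c1 | intermediate
4 | 1-[2-(3-isopropoxyphenyl)ethyl]-3,5-dimethoxybenzene | COc1cc(CCc2cccc(OC(C)C)c2)cc(OC)c1 | intermediate
5 | 4-(benzyloxy)benzyl bromide | BrCc1ccc(OCc2ccccc2)cc1 | starting material
6 | 2-[4-(benzyloxy)benzyl]-1,3-dimethoxy-5-[2-(3-isopropoxyphenyl)ethyl]benzene | COc1cc(CCc2cccc(OC(C)C)c2)cc(OC)c1Cc1ccc(OCc2ccccc2)cc1 | intermediate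
7 | 4-(benzyloxy)benzoyl chloride | O=C(Cl)c1ccc(OCc2ccccc2)cc1 | starting material
8 | [4-(benzyloxy)phenyl]{3-[4-(benzyloxy)benzyl]-2,4-dimethoxy-6-[2-(3-isopropoxyphenyl)ethyl]phenyl}methanone | COc1cc(CCc2cccc(OC(C)C)c2)c(C(=O)c2ccc(OCc3ccccc3)cc2)c(OC)c1Cc1ccc(OCc2ccccc2)cc1 | intermediate
9 | (4-hydroxyphenyl){2-hydroxy-3-(4-hydroxybenzyl)-6-[2-(3-hydroxyphenyl)ethyl]-4-methoxyphenyl}methanone | COc1cc(CCc2cccc(O)c2)c(C(=O)c2ccc(O)cc2)c(O)c1Cc1ccc(O)cc1 | intermediate
10 | bulbocodin D | COc1cc(CCc2cccc(O)c2)c(Cc2ccc(O)cc2)c(O)c1Cc1ccc(O)cc1 | target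

## Summary

Total step count: 6. Longest linear sequence: 6 steps (1/2 → 3 → 4 → 6 → 8 → 9 → 10).

Steps most likely to fail, each with a fallback:

1. **Step 4 (Friedel–Crafts aroylation).** The reacting position is hindered, three other alkoxy-arene rings compete, and acid could cause loss or migration of the 4-alkoxybenzyl group. Fallback: brominate 6 with NBS (MeCN, 0 °C) at the ring-A position, do Br/Li exchange (n-BuLi, −78 °C), add 4-(benzyloxy)benzaldehyde, and oxidise the benzhydrol (Dess–Martin periodinane) to ketone 8.

2. **Step 5 (one-pot BCl3 cleavage of four ethers while keeping one OMe).** Risks are incomplete isopropyl cleavage, over-demethylation, and benzyl-cation re-alkylation of the electron-rich rings. Fallback: change the protecting-group plan so ring B carries a benzyl ether (reduce the stilbene with diimide or Wilkinson's catalyst instead). Then cleave only the chelated OMe (1 equiv BCl3, −78 °C, or MgI2·OEt2), and finish with one hydrogenolysis (H2, Pd(OH)2/C, AcOH) that removes all benzyl ethers and reduces the diaryl C=O to CH2.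

3. **Step 6 (deoxygenation of a di-ortho-substituted, hydrogen-bonded ketone bearing free phenols).** The reduction may be sluggish, and TFA could promote trans-benzylation. Fallback: use a non-acidic quinone-methide pathway, either NaBH4 in aq. NaOH/THF at reflux, or ClCO2Et/Et3N then NaBH4 in THF/H2O, in which borohydride reduces the ketone and the resulting quinone methide in basic medium.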